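**Retrosynthetic overview**

- The strategy rests on ring carbon C8: it carries the C7 carbinol chain and lies between the two oxygenated ring carbons C9 (C=O) and C12 (C–OH), which are bridged by C10(Br)=C11. Read with C9 as alcohol and C12 as ketone, ring C8–C12 is a trans-4-hydroxy-5-alkylcyclopent-2-enone, the product type of a 2-furylcarbinol rearrangement, and C8–C3 with the C7/C6/C5 triol maps onto C1–C6 of D-galactose.
- Disconnections: C14=C15 (Z-selective Wittig), C12–C13 (allyl addition to a C12 ketone, followed by oxidation at C9, which transposes the enone), C8–C9 (4π-electrocyclisation of a 4-bromo-2-furylcarbinol), C8–furan (furyllithium plus sugar aldehyde), C3=C4 (cross-metathesis).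
- Ring order: the C3–C8 chain is cut from the pyranoside, the bromofuran is attached at C8, C1–C2 are added, the only carbocycle (C8–C12) is closed, and C13/C14 and C15–C20 are attached last.

Key step: step 10

Remark (assumption): locants follow prostanoid numbering (C1 ester carbon, C8–C12 ring, C20 chain end), so the target is read as methyl (5S,6S,7S,8R,12S,14Z,17Z)-10-bromo-5,6,7,12-tetrahydroxy-9-oxoprosta-10,14,17-trien-1-oate. Compounds 10, 11, 13 and 14 are carried as mixtures of C8 epimers because C8 becomes planar in step 10.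

**Route**

Step 1
Reactants: 1 methyl α-D-galactopyranoside
Product: 2 methyl 6-deoxy-6-iodo-α-D-galactopyranoside
Conditions: I2, PPh3, imidazole, THF, reflux
Reagents that add atoms: iodine, II
Why: Appel-type iodination under Garegg–Samuelsson conditions, in which the alkoxyphosphonium salt forms and is displaced by iodide only at the unhindered primary C6 hydroxyl, so the secondary hydroxyls and all stereocentres stay untouched.

Step 2
Reactants: 2 methyl 6-deoxy-6-iodo-α-D-galactopyranoside
Product: 3 methyl 6-deoxy-6-iodo-3,4-O-isopropylidene-α-D-galactopyranoside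
Conditions: Me2C(OMe)2, TsOH·H2O (cat.), acetone, rt
Reagents that add atoms: 2,2-dimethoxypropane, COC(C)(C)OC
Why: Acid-catalysed transacetalisation, in which only O3 and O4 are cis and so close the five-membered dioxolane, leaving O2 free.

Step 3
Reactants: 3 methyl 6-deoxy-6-iodo-3,4-O-isopropylidene-α-D-galactopyranoside
Product: 4 methyl 6-deoxy-6-iodo-3,4-O-isopropylidene-2-O-(methoxymethyl)-α-D-galactopyranoside
Conditions: MOMCl, iPr2NEt, CH2Cl2, 0 °C to rt
Reagents that add atoms: chloromethyl methyl ether, COCCl
Why: O-Alkylation of the single free hydroxyl with the α-chloro ether gives the MOM ether, deliberately an ether and not a silyl group at the future O7, so that this oxygen can later bind the C12 enol.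

Step 4
Reactants: 4 methyl 6-deoxy-6-iodo-3,4-O-isopropylidene-2-O-(methoxymethyl)-α-D-galactopyranoside
Product: 5 5,6-dideoxy-3,4-O-isopropylidene-2-O-(methoxymethyl)-L-arabino-hex-5-enose
Conditions: Zn dust (activated), THF/H2O 4:1, sonication, 40 °C; crude aldehyde dried azeotropically and used at once
Reagents that add atoms: none
Why: Bernet–Vasella reductive fragmentation, in which zinc inserts into the C6–I bond and the organozinc expels the ring oxygen, collapsing the methyl acetal to the aldehyde without touching sugar C2–C4 (the future C7, C6, C5); immediate use avoids epimerisation at the α-alkoxy centre C7.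

Step 5
Reactants: 6 3-bromofuran
Product: 8 3-bromo-2-(trimethylsilyl)furan, via 3-bromo-2-lithiofuran 7 (not isolated)
Conditions: LiN(iPr)2, THF, −78 °C; then Me3SiCl, −78 °C to rt
Reagents that add atoms: chlorotrimethylsilane, C[Si](C)(C)Cl
Why: Directed deprotonation, since the C2 proton flanked by oxygen and bromine is the most acidic and is removed at −78 °C without halogen migration, and silylation then blocks this position.

Step 6
Reactants: 8 3-bromo-2-(trimethylsilyl)furan; 5 5,6-dideoxy-3,4-O-isopropylidene-2-O-(methoxymethyl)-L-arabino-hex-5-enose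
Product: 10 [4-bromo-5-(trimethylsilyl)furan-2-yl]carbinol (C8 epimers), via 3-bromo-5-lithio-2-(trimethylsilyl)furan 9 (not isolated)
Conditions: 8, LiN(iPr)2, THF, −78 °C; then 5 in THF, −78 °C; H2O quench
Reagents that add atoms: none
Why: With C2 blocked, amide-base lithiation occurs at the remaining α-position and 1,2-addition of the furyllithium to the aldehyde forms the C8–furan bond; the configuration of the new C8 carbinol is irrelevant because this centre is ionised in step 10.

Step 7
Reactants: 10 [4-bromo-5-(trimethylsilyl)furan-2-yl]carbinol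
Product: 11 (4-bromofuran-2-yl)carbinol with C7 OMOM, C5/C6 acetonide and terminal C3=C4 vinyl group (C8 epimers)
Conditions: Bu4NF, THF, 0 °C to rt
Reagents that add atoms: none
Why: Fluoride-induced protodesilylation of the α-silylfuran, helped by the adjacent bromine that stabilises the developing furyl anion, frees the furan position that must take up water in step 10.

Step 8
Reactants: 11 (4-bromofuran-2-yl)carbinol; 12 methyl but-3-enoate
Product: 13 methyl (3E,5S,6S,7S)-8-(4-bromofuran-2-yl)-8-hydroxy-5,6-(isopropylidenedioxy)-7-(methoxymethoxy)oct-3-enoate (C8 epimers)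
Conditions: 12 (5 equiv), second-generation Grubbs catalyst RuCl2(=CHPh)(PCy3)(H2IMes) (5 mol %), 1,4-benzoquinone (10 mol %), CH2Cl2, 40 °C
Reagents that add atoms: none
Why: Olefin cross-metathesis, in which the hindered vinyl group next to the acetal does not homodimerise and is intercepted by the ruthenium alkylidene of the unhindered ester olefin used in excess; alkene geometry and any migration into conjugation do not matter because the double bond is reduced next.

Step 9
Reactants: 13 methyl (3E,5S,6S,7S)-8-(4-bromofuran-2-yl)-8-hydroxy-5,6-(isopropylidenedioxy)-7-(methoxymethoxy)oct-3-enoate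
Product: 14 methyl (5S,6S,7S)-8-(4-bromofuran-2-yl)-8-hydroxy-5,6-(isopropylidenedioxy)-7-(methoxymethoxy)octanoate (C8 epimers)
Conditions: 2-nitrobenzenesulfonylhydrazide, Et3N, CH2Cl2, rt
Reagents that add atoms: none
Why: Diimide reduction, in which the diimide made in the flask transfers two hydrogens concertedly to the unpolarised C3=C4 bond and leaves the aromatic furan, the furyl bromide and the furfurylic C8–O bond untouched, all of which a heterogeneous hydrogenation would endanger.

Step 10
Reactants: 14 methyl (5S,6S,7S)-8-(4-bromofuran-2-yl)-8-hydroxy-5,6-(isopropylidenedioxy)-7-(methoxymethoxy)octanoate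
Product: 15 methyl (5S,6S,7S)-7-[(1R,2S)-3-bromo-2-hydroxy-5-oxocyclopent-3-en-1-yl]-5,6-(isopropylidenedioxy)-7-(methoxymethoxy)heptanoate (C12 ketone, C10 bromide, C9–OH trans to the C8 chain)
Conditions: Dy(OTf)3 (10 mol %), tBuOH/H2O 5:1, 80 °C
Reagents that add atoms: water, O
Why: Proposed new method: Dy(OTf)3 ionises the C8 carbinol to the furfuryl cation, water adds at the free furan α-carbon (C9), and opening of the furan C–O bond gives the hydroxypentadienyl cation C8=C12(OH)–C11=C10(Br)–C9(+)–OH, which closes by thermal conrotatory 4π-electrocyclisation (the cyclopentene C8–C9–C10–C11–C12 forms through the C8–C9 bond) and tautomerises to the C12 enone, the furan oxygen ending as the C12 carbonyl. The closest known reaction is the Piancatelli rearrangement of 2-furylcarbinols to trans-4-hydroxy-5-substituted cyclopent-2-enones, which has not been shown for a 4-bromofuran or with an α-alkoxy stereocentre as the control element. C9 is unsubstituted, the fast classical case, and the bromine sits on an inner carbon of the cation, where it does not block water attack and ends as the vinylic bromide at C10. The trans relation of the C9 hydroxyl and the C8 chain follows from conrotation of the two outward-pointing termini. The absolute sense at C8 must come from C7: with the MOM oxygen held in the dienol plane by hydrogen bonding or chelation to the C12 enol oxygen, H7 and C6 lie on opposite faces, and C9 should bond to the C8 face anti to the C6 dioxolane carbon, which gives 8R. The nearly neutral aqueous medium is chosen so that a 1,2-hydride shift from C7, capture of the cation by the O5 acetal oxygen and hydrolysis of the β-bromoenone or the acetonide stay slow.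

Step 11
Reactants: 15 cyclopentenone (C12 ketone); 16 allyl bromide
Product: 18 methyl (5S,6S,7S)-7-[(1R,2S,5S)-5-allyl-3-bromo-2,5-dihydroxycyclopent-3-en-1-yl]-5,6-(isopropylidenedioxy)-7-(methoxymethoxy)heptanoate, via allylindium dibromide 17 (not isolated)
Conditions: In powder, 16, THF/H2O 4:1, rt
Reagents that add atoms: none
Why: Barbier allylation, in which the allylindium species adds 1,2 to the C12 ketone (the methyl ester is inert and the six-membered carbonyl-addition transition state disfavours attack at the brominated β-carbon) from the face opposite the adjacent C8 side chain, the face carrying only the small C9 hydroxyl, so C12 is set with the allyl group trans to the chain.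

Step 12
Reactants: 18 C12 tertiary allylic alcohol (9,12-diol)
Product: 19 9,12-bis(triethylsilyl) ether of 18
Conditions: Et3SiOTf, 2,6-lutidine, CH2Cl2, −78 to 0 °C
Reagents that add atoms: triethylsilyl trifluoromethanesulfonate, CC[Si](CC)(CC)OS(=O)(=O)C(F)(F)F
Why: Silyl triflate silylation is forceful enough for the tertiary C12 hydroxyl as well as the secondary C9 hydroxyl, and at low temperature with a hindered pyridine the MOM ether and the acetonide are not activated.

Step 13
Reactants: 19 9,12-bis(triethylsilyl) ether
Product: 21 C14 aldehyde (12-CH2CHO) with C9 and C12 triethylsilyl ethers, via vicinal diol 20 (not isolated)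
Conditions: OsO4 (2 mol %), NaIO4, 2,6-lutidine, dioxane/H2O 3:1, rt
Reagents that add atoms: osmium tetroxide, O=[Os](=O)(=O)=O; sodium periodate, [Na+].[O-]I(=O)(=O)=O
Why: Lemieux–Johnson oxidation, in which OsO4 dihydroxylates the monosubstituted terminal alkene far faster than the trisubstituted, bromine-bearing ring alkene flanked by two silyloxy carbons, and periodate cleaves the diol to the C14 aldehyde under lutidine buffering that spares the silyl ethers.

Step 14
Reactants: 22 (Z)-hex-3-en-1-ol
Product: 23 (Z)-1-bromohex-3-ene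
Conditions: CBr4, PPh3, CH2Cl2, 0 °C
Reagents that add atoms: carbon tetrabromide, BrC(Br)(Br)Br
Why: Appel bromination replaces the primary hydroxyl by SN2 displacement under neutral conditions that neither touch nor isomerise the Z alkene.

Step 15
Reactants: 23 (Z)-1-bromohex-3-ene
Product: 24 [(Z)-hex-3-en-1-yl]triphenylphosphonium bromide
Conditions: PPh3, MeCN, reflux
Reagents that add atoms: triphenylphosphine, c1ccc(cc1)P(c1ccccc1)c1ccccc1
Why: SN2 quaternisation of triphenylphosphine by the primary bromide gives the phosphonium salt.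

Step 16
Reactants: 24 [(Z)-hex-3-en-1-yl]triphenylphosphonium bromide; 21 C14 aldehyde
Product: 26 bis(triethylsilyl) ether carrying the complete (2Z,5Z)-octa-2,5-dienyl chain at C12, via phosphonium ylide 25 (not isolated)
Conditions: 24, NaN(SiMe3)2, THF, −78 to 0 °C; then 21, −78 °C to rt
Reagents that add atoms: none
Why: Wittig olefination with a non-stabilised, lithium-free ylide at −78 °C goes through the kinetically formed cis-oxaphosphetane and so sets C14=C15 as Z, while the low temperature holds back enolisation and β-elimination of the C12 silyloxy group and the C17=C18 Z alkene is carried in unchanged.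

Step 17
Reactants: 26 bis(triethylsilyl) ether with the dienyl chain
Product: 27 9,12-diol with the (14Z,17Z)-diene, C7 OMOM and C5/C6 acetonide
Conditions: HF·pyridine, pyridine, THF, 0 °C to rt
Reagents that add atoms: none
Why: Buffered HF·pyridine cleaves both triethylsilyl ethers through Si–F bond formation while the MOM ether, acetonide, methyl ester, vinyl bromide and skipped diene survive.

Step 18
Reactants: 27 9,12-diol
Product: 28 methyl (14Z,17Z)-10-bromo-12-hydroxy-5,6-(isopropylidenedioxy)-7-(methoxymethoxy)-9-oxoprosta-10,14,17-trienoate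
Conditions: Dess–Martin periodinane, NaHCO3, CH2Cl2, 0 °C to rt
Reagents that add atoms: none
Why: Dess–Martin oxidation can touch only the secondary allylic C9 hydroxyl (C12 is tertiary), and the new ketone is conjugated to C10=C11, so the 2-bromoenone of the target appears, transposed relative to the enone of 15, while C8 and C12 are unaffected under bicarbonate buffering.

Step 19
Reactants: 28 protected 2-bromoenone
Product: 29 methyl (5S,6S,7S,8R,12S,14Z,17Z)-10-bromo-5,6,7,12-tetrahydroxy-9-oxoprosta-10,14,17-trien-1-oate (target)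
Conditions: Me2BBr, CH2Cl2, −78 °C; then NaHCO3 aq/THF
Reagents that add atoms: none
Why: Me2BBr is an acetal-selective Lewis acid that cleaves the MOM ether and the acetonide at −78 °C; the tertiary C12 hydroxyl is now γ to the enone carbonyl, so its ionisation is disfavoured, and the low temperature with bicarbonate quench limits β-elimination across C7–C8 and δ-lactonisation of the 5-hydroxy ester.

**Compound list**

1 | methyl α-D-galactopyranoside | CO[C@H]1O[C@H](CO)[C@H](O)[C@H](O)[C@H]1O | starting material
2 | methyl 6-deoxy-6-iodo-α-D-galactopyranoside | CO[C@H]1O[C@H](CI)[C@H](O)[C@H](O)[C@H]1O | intermediate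
3 | methyl 6-deoxy-6-iodo-3,4-O-isopropylidene-α-D-galactopyranoside | CO[C@H]1O[C@H](CI)[C@@H]2OC(C)(C)O[C@@H]2[C@H]1O | intermediate
4 | methyl 6-deoxy-6-iodo-3,4-O-isopropylidene-2-O-(methoxymethyl)-α-D-galactopyranoside | CO[C@H]1O[C@H](CI)[C@@H]2OC(C)(C)O[C@@H]2[C@H]1OCOC | intermediate
5 | 5,6-dideoxy-3,4-O-isopropylidene-2-O-(methoxymethyl)-L-arabino-hex-5-enose (C8 aldehyde, C7 OMOM, C5/C6 acetonide, C3=C4 vinyl) | O=C[C@H](OCOC)[C@H]1OC(C)(C)O[C@H]1C=C | intermediate
6 | 3-bromofuran | Brc1ccoc1 | starting material
7 | 3-bromo-2-lithiofuran (not isolated) | [Li]c1occc1Br | intermediate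
8 | 3-bromo-2-(trimethylsilyl)furan | C[Si](C)(C)c1occc1Br | intermediate
9 | 3-bromo-5-lithio-2-(trimethylsilyl)furan (not isolated) | [Li]c1cc(Br)c([Si](C)(C)C)o1 | intermediate
10 | [4-bromo-5-(trimethylsilyl)furan-2-yl]carbinol: C8 secondary alcohol (both epimers), (7S)-OMOM, (5S,6S)-acetonide, terminal C3=C4 vinyl | OC(c1cc(Br)c([Si](C)(C)C)o1)[C@H](OCOC)[C@H]1OC(C)(C)O[C@H]1C=C | intermediate
11 | (4-bromofuran-2-yl)carbinol: as 10 without the silyl group (C8 epimers) | OC(c1cc(Br)co1)[C@H](OCOC)[C@H]1OC(C)(C)O[C@H]1C=C | intermediate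
12 | methyl but-3-enoate | C=CCC(=O)OC | starting material
13 | methyl (3E,5S,6S,7S)-8-(4-bromofuran-2-yl)-8-hydroxy-5,6-(isopropylidenedioxy)-7-(methoxymethoxy)oct-3-enoate (C8 epimers) | OC(c1cc(Br)co1)[C@H](OCOC)[C@H]1OC(C)(C)O[C@H]1/C=C/CC(=O)OC | intermediate
14 | methyl (5S,6S,7S)-8-(4-bromofuran-2-yl)-8-hydroxy-5,6-(isopropylidenedioxy)-7-(methoxymethoxy)octanoate (C8 epimers) | OC(c1cc(Br)co1)[C@H](OCOC)[C@H]1OC(C)(C)O[C@H]1CCCC(=O)OC | intermediate
15 | methyl (5S,6S,7S)-7-[(1R,2S)-3-bromo-2-hydroxy-5-oxocyclopent-3-en-1-yl]-5,6-(isopropylidenedioxy)-7-(methoxymethoxy)heptanoate | O=C1C=C(Br)[C@@H](O)[C@@H]1[C@H](OCOC)[C@H]2OC(C)(C)O[C@H]2CCCC(=O)OC | intermediate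
16 | allyl bromide | C=CCBr | starting material
17 | allylindium dibromide, drawn as the simplest component of the allylindium species (not isolated) | C=CC[In](Br)Br | intermediate
18 | methyl (5S,6S,7S)-7-[(1R,2S,5S)-5-allyl-3-bromo-2,5-dihydroxycyclopent-3-en-1-yl]-5,6-(isopropylidenedioxy)-7-(methoxymethoxy)heptanoate (allyl trans to the C8 chain) | C=CC[C@@]1(O)C=C(Br)[C@@H](O)[C@@H]1[C@H](OCOC)[C@H]2OC(C)(C)O[C@H]2CCCC(=O)OC | intermediate
19 | 9,12-bis(triethylsilyl) ether of 18 | C=CC[C@@]1(O[Si](CC)(CC)CC)C=C(Br)[C@@H](O[Si](CC)(CC)CC)[C@@H]1[C@H](OCOC)[C@H]2OC(C)(C)O[C@H]2CCCC(=O)OC | intermediate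
20 | vicinal diol from dihydroxylation of the allyl group of 19 (C14 epimers, not isolated) | OCC(O)C[C@@]1(O[Si](CC)(CC)CC)C=C(Br)[C@@H](O[Si](CC)(CC)CC)[C@@H]1[C@H](OCOC)[C@H]2OC(C)(C)O[C@H]2CCCC(=O)OC | intermediate
21 | C14 aldehyde: 12-(2-oxoethyl) compound with C9 and C12 triethylsilyl ethers | O=CC[C@@]1(O[Si](CC)(CC)CC)C=C(Br)[C@@H](O[Si](CC)(CC)CC)[C@@H]1[C@H](OCOC)[C@H]2OC(C)(C)O[C@H]2CCCC(=O)OC | intermediate
22 | (Z)-hex-3-en-1-ol | CC/C=C\CCO | starting material
23 | (Z)-1-bromohex-3-ene | CC/C=C\CCBr | intermediate
24 | [(Z)-hex-3-en-1-yl]triphenylphosphonium bromide | CC/C=C\CC[P+](c1ccccc1)(c1ccccc1)c1ccccc1.[Br-] | intermediate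
25 | [(Z)-hex-3-enylidene]triphenylphosphorane (not isolated) | CC/C=C\CC=P(c1ccccc1)(c1ccccc1)c1ccccc1 | intermediate
26 | methyl (14Z,17Z)-10-bromo-5,6-(isopropylidenedioxy)-7-(methoxymethoxy)-9,12-bis(triethylsilyloxy)prosta-10,14,17-trienoate | CC/C=C\C/C=C\C[C@@]1(O[Si](CC)(CC)CC)C=C(Br)[C@@H](O[Si](CC)(CC)CC)[C@@H]1[C@H](OCOC)[C@H]2OC(C)(C)O[C@H]2CCCC(=O)OC | intermediate
27 | methyl (14Z,17Z)-10-bromo-9,12-dihydroxy-5,6-(isopropylidenedioxy)-7-(methoxymethoxy)prosta-10,14,17-trienoate | CC/C=C\C/C=C\C[C@@]1(O)C=C(Br)[C@@H](O)[C@@H]1[C@H](OCOC)[C@H]2OC(C)(C)O[C@H]2CCCC(=O)OC | intermediate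
28 | methyl (14Z,17Z)-10-bromo-12-hydroxy-5,6-(isopropylidenedioxy)-7-(methoxymethoxy)-9-oxoprosta-10,14,17-trienoate | CC/C=C\C/C=C\C[C@@]1(O)C=C(Br)C(=O)[C@@H]1[C@H](OCOC)[C@H]2OC(C)(C)O[C@H]2CCCC(=O)OC | intermediate
29 | methyl (5S,6S,7S,8R,12S,14Z,17Z)-10-bromo-5,6,7,12-tetrahydroxy-9-oxoprosta-10,14,17-trien-1-oate (CNP0143456.1) | CC/C=C\C/C=C\C[C@@]1(O)C=C(Br)C(=O)[C@@H]1[C@H](O)[C@@H](O)[C@@H](O)CCCC(=O)OC | target

**Step count and risks**

Total step count: 19. Longest linear sequence: 16 steps (steps 1–4, 6–13 and 16–19, from methyl α-D-galactopyranoside).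

Steps most likely to fail:

1. Step 10 (labelled step). Ionisation at C8 may be slowed by the neighbouring C7 ether and the ring bromine, so that acetal hydrolysis, hydride migration from C7 or hydrolysis of the vinylogous acyl bromide outrun the electrocyclisation; the conrotation may also show poor facial selectivity. The fallback uses known chemistry and avoids the furfuryl cation: it sets out from furylcarbinol 14 and comes back to the route at cyclopentenone 15, forming the same C8–C9 bond by an intramolecular aldol reaction. Compound 14 is acylated with O-phenyl chlorothionoformate (pyridine, DMAP, CH2Cl2) to the O-phenyl thionocarbonate F1. Barton–McCombie deoxygenation (Bu3SnH, AIBN, toluene, 80 °C) should then give the 2-alkyl-4-bromofuran F2, in which C8 is a CH2 group. Oxidative opening of the furan with NBS and NaHCO3 in aqueous acetone at −20 °C should give the cis-configured bromo keto enal F3 (C12 ketone, C9 aldehyde). Buffered aldol closure of the C8 enolate on the C9 aldehyde (pH 7 to 8 phosphate, aqueous dioxane, 40 °C), the classical way from 2-alkylfurans to 4-hydroxy-5-alkylcyclopentenones, should give 15 with the C9 hydroxyl trans to the C8 chain. The two trans isomers that differ in ring face relative to C7 would be separated at this point.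

2. Step 11. The zero-valent metal may reduce or displace the vinylogous acyl bromide, the unprotected β-hydroxy ketone may undergo retro-aldol cleavage or dehydration in the aqueous medium, and coordination of the C9 hydroxyl to the metal may erode the facial preference. The fallback sets out from 15 and comes back at bis-silyl ether 19; it replaces the aqueous Barbier reaction on the free hydroxy ketone by addition of a preformed organocerium reagent to the protected ketone. Compound 15 is silylated (Et3SiCl, imidazole, DMF, 0 °C) to the C9 triethylsilyl ether F4. CH2=CHCH2MgBr premixed with anhydrous CeCl3 (THF, −78 °C) should add to C12 anti to the C8 chain, now under purely steric control, to give the tertiary alcohol F5. Et3SiOTf with 2,6-lutidine then gives 19.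

3. Step 16. The basic ylide may enolise aldehyde 21 and expel the C12 silyloxy group by β-elimination, or the olefination may lose Z-selectivity. The fallback sets out from 15 and comes back at diene 26; it builds C14=C15 by alkyne coupling and cis-reduction in place of the aldehyde and Wittig pair. Indium-mediated Barbier propargylation of 15 (propargyl bromide, In powder, THF/H2O) should give the homopropargylic alcohol F6 with the same facial sense as step 11. Et3SiOTf with 2,6-lutidine gives the bis(triethylsilyl) ether F7. Copper-mediated coupling of the terminal alkyne with (Z)-1-bromopent-2-ene (CuI, NaI, Cs2CO3, DMF) gives the skipped enyne F8. Semi-hydrogenation (H2, Pd on CaCO3 poisoned with Pb(OAc)2, quinoline, EtOAc, stopped after one equivalent) should give 26.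

**Further compounds**

F1 | step 10 | O-phenyl thionocarbonate of furylcarbinol 14 (C8 epimers) | S=C(Oc1ccccc1)OC(c1cc(Br)co1)[C@H](OCOC)[C@H]1OC(C)(C)O[C@H]1CCCC(=O)OC
F2 | step 10 | methyl (5S,6R,7S)-8-(4-bromofuran-2-yl)-5,6-(isopropylidenedioxy)-7-(methoxymethoxy)octanoate (C8 deoxygenated) | Brc1coc(C[C@H](OCOC)[C@H]2OC(C)(C)O[C@H]2CCCC(=O)OC)c1
F3 | step 10 | cis-bromo keto enal: methyl (5S,6R,7S)-11-bromo-5,6-(isopropylidenedioxy)-7-(methoxymethoxy)-9,12-dioxododec-10-enoate, acyl and formyl groups cis | O=C/C(Br)=C\C(=O)C[C@H](OCOC)[C@H]1OC(C)(C)O[C@H]1CCCC(=O)OC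
F4 | step 11 | C9 triethylsilyl ether of cyclopentenone 15 | O=C1C=C(Br)[C@@H](O[Si](CC)(CC)CC)[C@@H]1[C@H](OCOC)[C@H]2OC(C)(C)O[C@H]2CCCC(=O)OC
F5 | step 11 | C12 tertiary allyl carbinol with C9 triethylsilyl ether | C=CC[C@@]1(O)C=C(Br)[C@@H](O[Si](CC)(CC)CC)[C@@H]1[C@H](OCOC)[C@H]2OC(C)(C)O[C@H]2CCCC(=O)OC
F6 | step 16 | C12 tertiary homopropargylic alcohol (12-prop-2-ynyl, 9,12-diol) | C#CC[C@@]1(O)C=C(Br)[C@@H](O)[C@@H]1[C@H](OCOC)[C@H]2OC(C)(C)O[C@H]2CCCC(=O)OC
F7 | step 16 | 9,12-bis(triethylsilyl) ether of the homopropargylic alcohol | C#CC[C@@]1(O[Si](CC)(CC)CC)C=C(Br)[C@@H](O[Si](CC)(CC)CC)[C@@H]1[C@H](OCOC)[C@H]2OC(C)(C)O[C@H]2CCCC(=O)OC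
F8 | step 16 | skipped enyne: 12-[(5Z)-oct-5-en-2-ynyl] bis(triethylsilyl) ether | CC/C=C\CC#CC[C@@]1(O[Si](CC)(CC)CC)C=C(Br)[C@@H](O[Si](CC)(CC)CC)[C@@H]1[C@H](OCOC)[C@H]2OC(C)(C)O[C@H]2CCCC(=O)OC
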